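## Retrosynthetic overview

1. Lactone last: C8–C17 bond by copper hydride reductive aldol of a C7 acrylate onto a C8 ketone (sets C8 and C17).
2. Ten-membered ring: C6–C7 bond by intramolecular chromium γ-chloroallylation of a C7 aldehyde (sets C6–Cl and C7–O, forms C5=C16); this is the new step.
3. Seco chain: C8–C9 from a glyoxal-derived dithiane anion and a ring A aldehyde; C2–C3 from Zr-to-Zn alkenylation with a four-carbon chloro-enyne.
4. Ring A: epoxide-initiated cation–olefin cyclisation of an 8-oxygenated geranyl acetate (sets C1 and C10; C14 is corrected later by oxidation/reduction).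
5. First stereocentres (C1/C14 epoxide): amine-catalysed asymmetric epoxidation of achiral 8-oxogeranyl acetate. Ring order: ring A, then the ten-membered ring, then the lactone.

Assumption: locants in the text (C1–C20) follow briarane numbering; systematic names carry their own numbering. TBS = tert-butyldimethylsilyl.

## Route

Step 1
Reactants: 1 geranyl acetate
Product: 3 (2E,6E)-3,7-dimethyl-8-oxoocta-2,6-dien-1-yl acetate, via allylic alcohol 2 (not isolated)
Conditions: SeO2 (10 mol%), t-BuOOH, salicylic acid (cat.), CH2Cl2, rt; then MnO2, CH2Cl2, rt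
Reagents that add atoms: tert-butyl hydroperoxide, CC(C)(C)OO
Why: Riley allylic oxidation (ene reaction then [2,3]-shift) attacks the E-methyl of the more electron-rich distal alkene, and MnO2 takes the allylic alcohol to the E-enal; no stereocentre is formed.

Step 2
Reactants: 3 (2E,6E)-3,7-dimethyl-8-oxoocta-2,6-dien-1-yl acetate
Product: 5 (E)-5-[(2R,3R)-3-(hydroxymethyl)-3-methyloxiran-2-yl]-3-methylpent-2-en-1-yl acetate, via epoxy aldehyde 4 (not isolated)
Conditions: 9-amino-9-deoxy-epi-quinidine·2CF3CO2H (10 mol%), 50% aq. H2O2, 1,4-dioxane, 40 °C; then NaBH4, MeOH, 0 °C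
Reagents that add atoms: hydrogen peroxide, OO
Why: Primary-amine iminium-catalysed asymmetric Weitz–Scheffer epoxidation of an α-branched enal touches only the conjugated alkene and gives the trans epoxide, setting C14 and C1 as the first stereocentres; the amine pseudo-enantiomer (quinidine- or quinine-derived) is the one that gives the (R,R) epoxy alcohol, and borohydride reduces the aldehyde in the same flask.

Step 3
Reactants: 5 (E)-5-[(2R,3R)-3-(hydroxymethyl)-3-methyloxiran-2-yl]-3-methylpent-2-en-1-yl acetate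
Product: 6 (E)-5-[(2R,3R)-3-(TBS-oxymethyl)-3-methyloxiran-2-yl]-3-methylpent-2-en-1-yl acetate
Conditions: TBSCl, imidazole, DMF, 0 °C to rt
Reagents that add atoms: tert-butyldimethylsilyl chloride, CC(C)(C)[Si](C)(C)Cl
Why: Standard silylation gives a non-participating ether on C2–O so that no acyl group can attack the epoxide in the next step.

Step 4
Reactants: 6 (E)-5-[(2R,3R)-3-(TBS-oxymethyl)-3-methyloxiran-2-yl]-3-methylpent-2-en-1-yl acetate
Product: 8 (1R,2S,3S)-2-(TBS-oxymethyl)-3-(hydroxymethyl)-2-methyl-4-methylidenecyclohexan-1-ol, via cyclised acetate 7 (not isolated)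
Conditions: MeAlCl2 (2 equiv), CH2Cl2, −78 °C; then MeOH, K2CO3, 0 °C to rt
Reagents that add atoms: none
Why: Epoxide-initiated cation–olefin (Stork–Eschenmoser) cyclisation through a chair: C10 attacks C1 from the back (inversion at C1), the E-alkene puts C9 equatorial, so C15 ends axial and cis to C9 with C2 and C9 trans-diequatorial, and kinetic loss of a C20 proton gives the exocyclic alkene; methanolysis then frees C9–OH.

Step 5
Reactants: 8 (1R,2S,3S)-2-(TBS-oxymethyl)-3-(hydroxymethyl)-2-methyl-4-methylidenecyclohexan-1-ol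
Product: 9 (1S,2S)-2-(TBS-oxymethyl)-2-methyl-6-methylidene-3-oxocyclohexane-1-carbaldehyde
Conditions: Dess–Martin periodinane (2.5 equiv), NaHCO3, CH2Cl2, 0 °C to rt
Reagents that add atoms: none
Why: Buffered Dess–Martin oxidation takes both alcohols up, which erases the wrong (equatorial) C14 carbinol and gives the C9 aldehyde without moving the β,γ-alkene.

Step 6
Reactants: 10 2,2-dimethoxyacetaldehyde
Product: 11 2-(dimethoxymethyl)-1,3-dithiane
Conditions: propane-1,3-dithiol (1.0 equiv), MgBr2·OEt2 (cat.), Et2O, 0 °C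
Reagents that add atoms: propane-1,3-dithiol, SCCCS
Why: Mild Lewis-acid thioacetalisation converts the free aldehyde much faster than the dimethyl acetal, giving a glyoxal masked differently at its two carbons (C8 dithiane, C7 acetal).

Step 7
Reactants: 9 (1S,2S)-2-(TBS-oxymethyl)-2-methyl-6-methylidene-3-oxocyclohexane-1-carbaldehyde; 11 2-(dimethoxymethyl)-1,3-dithiane
Product: 13 (2S,3S)-2-(TBS-oxymethyl)-3-{[2-(dimethoxymethyl)-1,3-dithian-2-yl](hydroxy)methyl}-2-methyl-4-methylidenecyclohexan-1-one (both C9 epimers), via lithiodithiane 12 (not isolated)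
Conditions: 11 (1.15 equiv), n-BuLi (1.1 equiv), THF, −78 °C; then 9, −78 °C; aq. NH4Cl
Reagents that add atoms: none
Why: Corey–Seebach acyl-anion addition forms C8–C9 at the aldehyde in preference to the hindered neopentyl ketone; the C9 configuration is not needed because the carbinol is oxidised next.

Step 8
Reactants: 13 (2S,3S)-2-(TBS-oxymethyl)-3-{[2-(dimethoxymethyl)-1,3-dithian-2-yl](hydroxy)methyl}-2-methyl-4-methylidenecyclohexan-1-one
Product: 14 (2S,3S)-2-(TBS-oxymethyl)-3-{[2-(dimethoxymethyl)-1,3-dithian-2-yl]carbonyl}-2-methyl-4-methylidenecyclohexan-1-one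
Conditions: SO3·pyridine, DMSO, i-Pr2NEt, CH2Cl2, 0 °C
Reagents that add atoms: none
Why: Parikh–Doering oxidation tolerates the dithiane (periodinanes do not) and converges both C9 epimers on one diketone.

Step 9
Reactants: 14 (2S,3S)-2-(TBS-oxymethyl)-3-{[2-(dimethoxymethyl)-1,3-dithian-2-yl]carbonyl}-2-methyl-4-methylidenecyclohexan-1-one
Product: 15 (1S,2S,3S)-2-(TBS-oxymethyl)-3-{(S)-[2-(dimethoxymethyl)-1,3-dithian-2-yl](hydroxy)methyl}-2-methyl-4-methylidenecyclohexan-1-ol
Conditions: LiBH(s-Bu)3 (3 equiv), THF, −78 to −20 °C; aq. NH4Cl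
Reagents that add atoms: none
Why: Diastereoselective hydride reduction: the bulky borohydride attacks the C14 ketone equatorially to give the axial 14S alcohol (trans to C15), and reduces the C9 ketone under Felkin–Anh control from C10 (quaternary C1 anti to hydride) to give 9S.

Step 10
Reactants: 15 (1S,2S,3S)-2-(TBS-oxymethyl)-3-{(S)-[2-(dimethoxymethyl)-1,3-dithian-2-yl](hydroxy)methyl}-2-methyl-4-methylidenecyclohexan-1-ol
Product: 16 (1S,2S,3S)-3-{(S)-acetoxy[2-(dimethoxymethyl)-1,3-dithian-2-yl]methyl}-2-(TBS-oxymethyl)-2-methyl-4-methylidenecyclohexyl acetate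
Conditions: Ac2O, Et3N, DMAP, CH2Cl2, rt to 40 °C
Reagents that add atoms: acetic anhydride, CC(=O)OC(C)=O
Why: DMAP-catalysed acylation installs the C9 and C14 acetates of the target, which then serve as protecting groups.

Step 11
Reactants: 16 (1S,2S,3S)-3-{(S)-acetoxy[2-(dimethoxymethyl)-1,3-dithian-2-yl]methyl}-2-(TBS-oxymethyl)-2-methyl-4-methylidenecyclohexyl acetate
Product: 17 (1S,2S,3S)-3-{(S)-acetoxy[2-(dimethoxymethyl)-1,3-dithian-2-yl]methyl}-2-(hydroxymethyl)-2-methyl-4-methylidenecyclohexyl acetate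
Conditions: HF·pyridine, pyridine, THF, 0 °C to rt
Reagents that add atoms: none
Why: Buffered fluoride desilylation frees the C2 primary alcohol and leaves the acetal, dithiane and acetates intact.

Step 12
Reactants: 17 (1S,2S,3S)-3-{(S)-acetoxy[2-(dimethoxymethyl)-1,3-dithian-2-yl]methyl}-2-(hydroxymethyl)-2-methyl-4-methylidenecyclohexyl acetate
Product: 18 (1S,2R,3S)-3-{(S)-acetoxy[2-(dimethoxymethyl)-1,3-dithian-2-yl]methyl}-2-formyl-2-methyl-4-methylidenecyclohexyl acetate
Conditions: SO3·pyridine, DMSO, i-Pr2NEt, CH2Cl2, 0 °C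
Reagents that add atoms: none
Why: Parikh–Doering oxidation gives the non-enolisable C2 aldehyde on the quaternary centre.

Step 13
Reactants: 19 1,3-dichloropropan-2-one
Product: 20 1-chloro-2-(chloromethyl)but-3-yn-2-ol
Conditions: ethynylmagnesium bromide, THF, −78 °C; aq. NH4Cl at −78 °C
Reagents that add atoms: ethynylmagnesium bromide, C#C[Mg]Br
Why: Grignard 1,2-addition to the ketone; a cold quench stops the alkoxide from closing to an epoxide.

Step 14
Reactants: 20 1-chloro-2-(chloromethyl)but-3-yn-2-ol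
Product: 21 4-chloro-3-(chloromethyl)but-3-en-1-yne (E/Z mixture)
Conditions: POCl3, pyridine, 0 °C to rt
Reagents that add atoms: none
Why: E2 dehydration of the tertiary propargylic alcohol can only run toward a CH2Cl group, so it gives the chloro-enyne that carries C3–C6 and C16; the alkene geometry is irrelevant later.

Step 15
Reactants: 18 (1S,2R,3S)-3-{(S)-acetoxy[2-(dimethoxymethyl)-1,3-dithian-2-yl]methyl}-2-formyl-2-methyl-4-methylidenecyclohexyl acetate; 21 4-chloro-3-(chloromethyl)but-3-en-1-yne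
Product: 25 (1S,2R,3S)-3-{(S)-acetoxy[2-(dimethoxymethyl)-1,3-dithian-2-yl]methyl}-2-[(1S,2E)-1-acetoxy-5-chloro-4-(chloromethyl)penta-2,4-dienyl]-2-methyl-4-methylidenecyclohexyl acetate, via alkenylzirconocene 22 (not isolated), via alkenylzinc 23 (not isolated), via C2 carbinol 24 (not isolated)
Conditions: 21, Cp2Zr(H)Cl, CH2Cl2, rt; Me2Zn, toluene, −65 °C; (−)-MIB [3-exo-morpholinoisoborneol] (10 mol%), then 18, −30 to 0 °C; then Ac2O, Et3N, DMAP; aq. NH4Cl
Reagents that add atoms: acetic anhydride, CC(=O)OC(C)=O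
Why: Syn hydrozirconation of the terminal alkyne fixes the 3E alkene, Zr-to-Zn transmetalation and amino-alcohol-accelerated alkenylzinc addition form C2–C3 with the ligand enantiomer chosen to give 2S, and the zinc alkoxide is acetylated in the flask.

Step 16
Reactants: 25 (1S,2R,3S)-3-{(S)-acetoxy[2-(dimethoxymethyl)-1,3-dithian-2-yl]methyl}-2-[(1S,2E)-1-acetoxy-5-chloro-4-(chloromethyl)penta-2,4-dienyl]-2-methyl-4-methylidenecyclohexyl acetate
Product: 26 (1S,2R,3S)-3-[(S)-acetoxy(2-formyl-1,3-dithian-2-yl)methyl]-2-[(1S,2E)-1-acetoxy-5-chloro-4-(chloromethyl)penta-2,4-dienyl]-2-methyl-4-methylidenecyclohexyl acetate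
Conditions: PPTS, acetone–H2O (10:1), 50 °C
Reagents that add atoms: water, O
Why: Mild acetal hydrolysis frees the non-enolisable C7 aldehyde while the C8 ketone stays masked as the dithiane.

Step 17
Reactants: 26 (1S,2R,3S)-3-[(S)-acetoxy(2-formyl-1,3-dithian-2-yl)methyl]-2-[(1S,2E)-1-acetoxy-5-chloro-4-(chloromethyl)penta-2,4-dienyl]-2-methyl-4-methylidenecyclohexyl acetate
Product: 28 (1R,2S,3E,6S,7R,9S,10S,14S)-2,9,14-triacetoxy-6-chloro-7-hydroxy-1-methyl-5,11-dimethylidenebicyclo[8.4.0]tetradec-3-ene-8-spiro-2'-(1,3-dithiane), via allylchromium 27 (not isolated)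
Conditions: CrCl2 (10 equiv), THF–DMF (4:1), 0.002 M, syringe-pump addition of 26 over 8 h, rt; aq. sodium serinate
Reagents that add atoms: none
Why: Proposed new method: divalent chromium inserts only into the primary allylic C16–Cl bond, both vinyl chloride isomers funnel into one equilibrating allylchromium species whose chlorine-bearing γ-carbon (C6) adds to the tethered C7 aldehyde through a Zimmerman–Traxler chair with C8 and Cl equatorial, which closes the ten-membered ring, gives the anti C6–Cl/C7–OH pair and unveils C5=C16, with the aldehyde face (7R) expected from 1,3-anti induction by the C9 acetate and the trans-diequatorial ring A junction; the closest known reactions are the intermolecular chromium γ-chloroallylation of aldehydes with 1,3-dichloropropene (anti chlorohydrins) and intramolecular Nozaki–Hiyama allylation to ten-membered germacranolide rings.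

Step 18
Reactants: 28 (1R,2S,3E,6S,7R,9S,10S,14S)-2,9,14-triacetoxy-6-chloro-7-hydroxy-1-methyl-5,11-dimethylidenebicyclo[8.4.0]tetradec-3-ene-8-spiro-2'-(1,3-dithiane)
Product: 29 the 7-O-acryloyl ester of 28
Conditions: acryloyl chloride, i-Pr2NEt, CH2Cl2, −40 to 0 °C
Reagents that add atoms: acryloyl chloride, C=CC(=O)Cl
Why: Acylation of the hindered chlorohydrin oxygen under non-nucleophilic amine base (no epoxide closure) puts C17–C19 on O7.

Step 19
Reactants: 29 the 7-O-acryloyl ester of 28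
Product: 30 (1R,2S,3E,6S,7R,9S,10S,14S)-2,9,14-triacetoxy-7-(acryloyloxy)-6-chloro-1-methyl-5,11-dimethylidenebicyclo[8.4.0]tetradec-3-en-8-one
Conditions: PhI(OCOCF3)2, MeCN–H2O (9:1), 0 °C
Reagents that add atoms: water, O
Why: Oxidative dithiane hydrolysis with a hypervalent iodine reagent unmasks the C8 ketone under non-basic conditions that spare the β-chloro ketone, diene and acrylate.

Step 20
Reactants: 30 (1R,2S,3E,6S,7R,9S,10S,14S)-2,9,14-triacetoxy-7-(acryloyloxy)-6-chloro-1-methyl-5,11-dimethylidenebicyclo[8.4.0]tetradec-3-en-8-one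
Product: 32 CNP0178742.3, via silyl aldolate 31 (not isolated)
Conditions: Cu(OAc)2·H2O (5 mol%), rac-BINAP (5 mol%), (Me2HSi)2O, THF, rt; then 1 M HCl, THF, 0 °C
Reagents that add atoms: none
Why: Copper hydride reductive aldol cyclisation: 1,4-hydride addition makes C18 and a copper propionate enolate that can reach the C8 ketone only from the face of O7 with the C6–C7–C8–C9 torsion anti, giving the trans-fused lactone with 8R, and the chelated enolate places the C17 methyl cis to the new hydroxyl (17R, also the isomer with methyl trans to C9).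

## Compound list

1 | geranyl acetate | CC(=O)OC/C=C(\C)CCC=C(C)C | starting material
2 | (2E,6E)-8-hydroxy-3,7-dimethylocta-2,6-dien-1-yl acetate | CC(=O)OC/C=C(\C)CC/C=C(\C)CO | intermediate
3 | (2E,6E)-3,7-dimethyl-8-oxoocta-2,6-dien-1-yl acetate | CC(=O)OC/C=C(\C)CC/C=C(\C)C=O | intermediate
4 | (E)-5-[(2R,3S)-3-formyl-3-methyloxiran-2-yl]-3-methylpent-2-en-1-yl acetate | CC(=O)OC/C=C(\C)CC[C@H]1O[C@]1(C)C=O | intermediate
5 | (E)-5-[(2R,3R)-3-(hydroxymethyl)-3-methyloxiran-2-yl]-3-methylpent-2-en-1-yl acetate | CC(=O)OC/C=C(\C)CC[C@H]1O[C@]1(C)CO | intermediate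
6 | (E)-5-[(2R,3R)-3-(TBS-oxymethyl)-3-methyloxiran-2-yl]-3-methylpent-2-en-1-yl acetate | CC(=O)OC/C=C(\C)CC[C@H]1O[C@]1(C)CO[Si](C)(C)C(C)(C)C | intermediate
7 | [(1S,2S,3R)-2-(TBS-oxymethyl)-3-hydroxy-2-methyl-6-methylidenecyclohexyl]methyl acetate | C=C1CC[C@@H](O)[C@](C)(CO[Si](C)(C)C(C)(C)C)[C@H]1COC(C)=O | intermediate
8 | (1R,2S,3S)-2-(TBS-oxymethyl)-3-(hydroxymethyl)-2-methyl-4-methylidenecyclohexan-1-ol | C=C1CC[C@@H](O)[C@](C)(CO[Si](C)(C)C(C)(C)C)[C@H]1CO | intermediate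
9 | (1S,2S)-2-(TBS-oxymethyl)-2-methyl-6-methylidene-3-oxocyclohexane-1-carbaldehyde | C=C1CCC(=O)[C@](C)(CO[Si](C)(C)C(C)(C)C)[C@H]1C=O | intermediate
10 | 2,2-dimethoxyacetaldehyde | COC(OC)C=O | starting material
11 | 2-(dimethoxymethyl)-1,3-dithiane | COC(OC)C1SCCCS1 | intermediate
12 | 2-(dimethoxymethyl)-2-lithio-1,3-dithiane | [Li]C1(C(OC)OC)SCCCS1 | intermediate
13 | (2S,3S)-2-(TBS-oxymethyl)-3-{[2-(dimethoxymethyl)-1,3-dithian-2-yl](hydroxy)methyl}-2-methyl-4-methylidenecyclohexan-1-one (C9 epimers) | C=C1CCC(=O)[C@](C)(CO[Si](C)(C)C(C)(C)C)[C@H]1C(O)C2(C(OC)OC)SCCCS2 | intermediate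
14 | (2S,3S)-2-(TBS-oxymethyl)-3-{[2-(dimethoxymethyl)-1,3-dithian-2-yl]carbonyl}-2-methyl-4-methylidenecyclohexan-1-one | C=C1CCC(=O)[C@](C)(CO[Si](C)(C)C(C)(C)C)[C@H]1C(=O)C2(C(OC)OC)SCCCS2 | intermediate
15 | (1S,2S,3S)-2-(TBS-oxymethyl)-3-{(S)-[2-(dimethoxymethyl)-1,3-dithian-2-yl](hydroxy)methyl}-2-methyl-4-methylidenecyclohexan-1-ol | C=C1CC[C@H](O)[C@](C)(CO[Si](C)(C)C(C)(C)C)[C@H]1[C@H](O)C2(C(OC)OC)SCCCS2 | intermediate
16 | (1S,2S,3S)-3-{(S)-acetoxy[2-(dimethoxymethyl)-1,3-dithian-2-yl]methyl}-2-(TBS-oxymethyl)-2-methyl-4-methylidenecyclohexyl acetate | C=C1CC[C@H](OC(C)=O)[C@](C)(CO[Si](C)(C)C(C)(C)C)[C@H]1[C@H](OC(C)=O)C2(C(OC)OC)SCCCS2 | intermediate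
17 | (1S,2S,3S)-3-{(S)-acetoxy[2-(dimethoxymethyl)-1,3-dithian-2-yl]methyl}-2-(hydroxymethyl)-2-methyl-4-methylidenecyclohexyl acetate | C=C1CC[C@H](OC(C)=O)[C@](C)(CO)[C@H]1[C@H](OC(C)=O)C2(C(OC)OC)SCCCS2 | intermediate
18 | (1S,2R,3S)-3-{(S)-acetoxy[2-(dimethoxymethyl)-1,3-dithian-2-yl]methyl}-2-formyl-2-methyl-4-methylidenecyclohexyl acetate | C=C1CC[C@H](OC(C)=O)[C@](C)(C=O)[C@H]1[C@H](OC(C)=O)C2(C(OC)OC)SCCCS2 | intermediate
19 | 1,3-dichloropropan-2-one | ClCC(=O)CCl | starting material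
20 | 1-chloro-2-(chloromethyl)but-3-yn-2-ol | ClCC(O)(CCl)C#C | intermediate
21 | 4-chloro-3-(chloromethyl)but-3-en-1-yne (E/Z mixture) | ClCC(=CCl)C#C | intermediate
22 | chloro[(1E)-4-chloro-3-(chloromethyl)buta-1,3-dienyl]zirconocene | Cl[Zr](/C=C/C(CCl)=CCl)(C1C=CC=C1)C1C=CC=C1 | intermediate
23 | [(1E)-4-chloro-3-(chloromethyl)buta-1,3-dienyl](methyl)zinc | C[Zn]/C=C/C(CCl)=CCl | intermediate
24 | (1S,2S,3S)-3-{(S)-acetoxy[2-(dimethoxymethyl)-1,3-dithian-2-yl]methyl}-2-[(1S,2E)-5-chloro-4-(chloromethyl)-1-hydroxypenta-2,4-dienyl]-2-methyl-4-methylidenecyclohexyl acetate (formed as its zinc alkoxide) | C=C1CC[C@H](OC(C)=O)[C@](C)([C@@H](O)/C=C/C(CCl)=CCl)[C@H]1[C@H](OC(C)=O)C2(C(OC)OC)SCCCS2 | intermediate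
25 | (1S,2R,3S)-3-{(S)-acetoxy[2-(dimethoxymethyl)-1,3-dithian-2-yl]methyl}-2-[(1S,2E)-1-acetoxy-5-chloro-4-(chloromethyl)penta-2,4-dienyl]-2-methyl-4-methylidenecyclohexyl acetate | C=C1CC[C@H](OC(C)=O)[C@](C)([C@@H](OC(C)=O)/C=C/C(CCl)=CCl)[C@H]1[C@H](OC(C)=O)C2(C(OC)OC)SCCCS2 | intermediate
26 | (1S,2R,3S)-3-[(S)-acetoxy(2-formyl-1,3-dithian-2-yl)methyl]-2-[(1S,2E)-1-acetoxy-5-chloro-4-(chloromethyl)penta-2,4-dienyl]-2-methyl-4-methylidenecyclohexyl acetate | C=C1CC[C@H](OC(C)=O)[C@](C)([C@@H](OC(C)=O)/C=C/C(CCl)=CCl)[C@H]1[C@H](OC(C)=O)C2(C=O)SCCCS2 | intermediate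
27 | allylchromium dichloride formed from 26 at C16 | C=C1CC[C@H](OC(C)=O)[C@](C)([C@@H](OC(C)=O)/C=C/C(C[Cr](Cl)Cl)=CCl)[C@H]1[C@H](OC(C)=O)C2(C=O)SCCCS2 | intermediate
28 | (1R,2S,3E,6S,7R,9S,10S,14S)-2,9,14-triacetoxy-6-chloro-7-hydroxy-1-methyl-5,11-dimethylidenebicyclo[8.4.0]tetradec-3-ene-8-spiro-2'-(1,3-dithiane) | C=C1CC[C@H](OC(C)=O)[C@]2(C)[C@@H](OC(C)=O)/C=C/C(=C)[C@H](Cl)[C@H](O)C3(SCCCS3)[C@@H](OC(C)=O)[C@@H]12 | intermediate
29 | 7-O-acryloyl ester of 28 | C=C1CC[C@H](OC(C)=O)[C@]2(C)[C@@H](OC(C)=O)/C=C/C(=C)[C@H](Cl)[C@H](OC(=O)C=C)C3(SCCCS3)[C@@H](OC(C)=O)[C@@H]12 | intermediate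
30 | (1R,2S,3E,6S,7R,9S,10S,14S)-2,9,14-triacetoxy-7-(acryloyloxy)-6-chloro-1-methyl-5,11-dimethylidenebicyclo[8.4.0]tetradec-3-en-8-one | C=C1CC[C@H](OC(C)=O)[C@]2(C)[C@@H](OC(C)=O)/C=C/C(=C)[C@H](Cl)[C@H](OC(=O)C=C)C(=O)[C@@H](OC(C)=O)[C@@H]12 | intermediate
31 | 8-O-(1,1,3,3-tetramethyldisiloxanyl) ether of 32 | C=C1CC[C@H](OC(C)=O)[C@]2(C)[C@@H](OC(C)=O)/C=C/C(=C)[C@H](Cl)[C@@H]3OC(=O)[C@H](C)[C@@]3(O[Si](C)(C)O[SiH](C)C)[C@@H](OC(C)=O)[C@@H]12 | intermediate
32 | CNP0178742.3, (1R,2S,3E,6S,7R,8R,9S,10S,14S,17R)-2,9,14-triacetoxy-6-chloro-8-hydroxybriara-3,5(16),11(20)-trien-18,7-olide | C=C1CC[C@H](OC(C)=O)[C@]2(C)[C@@H](OC(C)=O)/C=C/C(=C)[C@H](Cl)[C@@H]3OC(=O)[C@H](C)[C@@]3(O)[C@@H](OC(C)=O)[C@@H]12 | target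

## Step count and risks

Total step count: 20 (17 on the main line, 1 for dithiane 11, 2 for enyne 21). Longest linear sequence: 17 steps (steps 1–5, 7–12, 15–20).

Steps most likely to fail:

Step 4 (cation–olefin cyclisation). The risk is endocyclic alkene isomers or hydride-shift ketone instead of the exocyclic alkene. Fallback: leave the cationic manifold for a radical one. Setting out from 6, catalytic Cp2TiCl (trivalent titanium, made from Cp2TiCl2 and Mn dust with collidine hydrochloride and Me3SiCl in THF) opens the epoxide homolytically at C1, the tertiary radical closes 6-endo on C10, and the C11 radical is trapped by titanium and lost by β-hydride elimination from C20, which gives the exocyclic alkene by mechanism. C1 epimers are separated after the same methanolysis and the route is rejoined at 8. No new compound is made.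

Step 17 (the proposed chromium γ-chloroallylation macrocyclisation). The risks are oligomerisation, further reduction of the product allylic chloride, or the wrong aldehyde face. Fallback with known reactions only, reversing the order of the two C–C bond formations; it sets out from 16 and comes back at 29. Acetal hydrolysis (PPTS, aqueous acetone) gives the C7 aldehyde F1. Intermolecular chromium γ-chloroallylation of F1 with 21 (CrCl2, THF–DMF) gives the anti chlorohydrin enyne F2. Hydrozirconation–iodination (Cp2Zr(H)Cl, then I2) gives the E-iodo diene F3, and acryloyl chloride gives the 7-O-acrylate F4. HF·pyridine frees the C2 alcohol F5 and Parikh–Doering oxidation gives the iodo aldehyde F6. Intramolecular Nozaki–Hiyama–Kishi coupling (CrCl2, NiCl2 cat., DMSO–THF, high dilution, short reaction time to spare the C6 chloride) closes C2–C3 to the macrocyclic allylic alcohol F7. Acetylation (Ac2O, DMAP) then gives 29.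

Step 20 (reductive aldol lactonisation). The risks are copper hydride attack on the allylic chloride or ketone, or the wrong C8/C17 outcome. Fallback: generate the enolate from a carbon–bromine bond instead of by hydride addition. Setting out from 28, acylation with racemic 2-bromopropanoyl bromide (its stereocentre is erased in the enolate) gives the bromo ester F8. PhI(OCOCF3)2 in aqueous MeCN unmasks the ketone F9. An intramolecular Reformatsky reaction (Zn dust activated with Me3SiCl, THF, 0 °C; aq. NH4Cl) closes the lactone and comes back at 32. A C17 epimer, if formed, is equilibrated with DBU.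

## Further compounds

F0 | step 4 | none | none
F1 | step 17 | (1S,2S,3S)-3-[(S)-acetoxy(2-formyl-1,3-dithian-2-yl)methyl]-2-(TBS-oxymethyl)-2-methyl-4-methylidenecyclohexyl acetate | C=C1CC[C@H](OC(C)=O)[C@](C)(CO[Si](C)(C)C(C)(C)C)[C@H]1[C@H](OC(C)=O)C2(C=O)SCCCS2
F2 | step 17 | anti chlorohydrin enyne: F1 with the formyl group replaced by (1R,2S)-2-chloro-1-hydroxy-3-methylidenepent-4-ynyl | C=C1CC[C@H](OC(C)=O)[C@](C)(CO[Si](C)(C)C(C)(C)C)[C@H]1[C@H](OC(C)=O)C2([C@@H](O)[C@@H](Cl)C(=C)C#C)SCCCS2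
F3 | step 17 | E-iodo diene: F2 with the ethynyl group converted to (E)-2-iodoethenyl | C=C1CC[C@H](OC(C)=O)[C@](C)(CO[Si](C)(C)C(C)(C)C)[C@H]1[C@H](OC(C)=O)C2([C@@H](O)[C@@H](Cl)C(=C)/C=C/I)SCCCS2
F4 | step 17 | 7-O-acryloyl ester of F3 | C=C1CC[C@H](OC(C)=O)[C@](C)(CO[Si](C)(C)C(C)(C)C)[C@H]1[C@H](OC(C)=O)C2([C@@H](OC(=O)C=C)[C@@H](Cl)C(=C)/C=C/I)SCCCS2
F5 | step 17 | C2 primary alcohol from F4 (TBS removed) | C=C1CC[C@H](OC(C)=O)[C@](C)(CO)[C@H]1[C@H](OC(C)=O)C2([C@@H](OC(=O)C=C)[C@@H](Cl)C(=C)/C=C/I)SCCCS2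
F6 | step 17 | C2 aldehyde from F5 | C=C1CC[C@H](OC(C)=O)[C@](C)(C=O)[C@H]1[C@H](OC(C)=O)C2([C@@H](OC(=O)C=C)[C@@H](Cl)C(=C)/C=C/I)SCCCS2
F7 | step 17 | 2-O-deacetyl-29 (macrocyclic 2S allylic alcohol) | C=C1CC[C@H](OC(C)=O)[C@]2(C)[C@@H](O)/C=C/C(=C)[C@H](Cl)[C@H](OC(=O)C=C)C3(SCCCS3)[C@@H](OC(C)=O)[C@@H]12
F8 | step 20 | 7-O-(2-bromopropanoyl) ester of 28 | C=C1CC[C@H](OC(C)=O)[C@]2(C)[C@@H](OC(C)=O)/C=C/C(=C)[C@H](Cl)[C@H](OC(=O)C(C)Br)C3(SCCCS3)[C@@H](OC(C)=O)[C@@H]12
F9 | step 20 | 8-ketone from F8 (dithiane removed) | C=C1CC[C@H](OC(C)=O)[C@]2(C)[C@@H](OC(C)=O)/C=C/C(=C)[C@H](Cl)[C@H](OC(=O)C(C)Br)C(=O)[C@@H](OC(C)=O)[C@@H]12
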